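**Retrosynthetic overview**
- The tertiary bromohydrin of ring B is made last from a 4-substituted cyclohexanone: methyl addition to a cis-2-bromo ketone, after bromination of an enol ether set by a chiral lithium amide. The exocyclic methylene comes from a Wittig reaction on a ketone that joins the ring-A CH2 to a 4-silyloxycyclohexyl ring.
- That ketone is cut at the carbonyl–ring B bond into the N-methoxy-N-methylamide of the ring-A epoxy acetic acid and a 4-silyloxycyclohexyl Grignard reagent from cyclohexane-1,4-diol.
- Feature used: in ring A (a 7-oxabicyclo[4.1.0]heptane) the epoxide oxygen on C1/C6 lies on the face of the CH2 linker on C2 and opposite the isopropenyl group on C3. A carboxyl group on that CH2 can reach C1 from this face, so the epoxide is traced to a cis-fused iodolactone of a cyclohex-2-enylacetic acid; the carboxyl carbon later becomes the methylene-bearing alkene carbon.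
- The acid comes from (S)-carvone by enolate alkylation trans to isopropenyl, reductive transposition of the enone and saponification; a methyl ester is used so that the acid is freed without acid.
- Ring formation order: γ-lactone (step 5, temporary), then epoxide (step 6). Both carbocycles are bought (carvone, cyclohexane-1,4-diol).

Key step: step 5

Assumption: the (S,S)-enantiomer of the chiral lithium amide in step 14 is taken to remove the α-proton that leads to the required enol ether, by analogy with the sense known for 4-alkylcyclohexanones; if the sense on this substrate is the reverse, the (R,R)-amide is used with no other change.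

Step 1
Reactants: 1 (S)-(+)-carvone; 2 methyl bromoacetate
Product: 4 methyl 2-[(1R,6S)-3-methyl-2-oxo-6-(prop-1-en-2-yl)cyclohex-3-en-1-yl]acetate (side chain trans to isopropenyl), via lithium dienolate 3 (not isolated)
Conditions: LiN(iPr)2, THF, −78 °C; then 2, −78 to −30 °C
Reagents that add atoms: none
Why: Kinetic deprotonation at the α'-methylene gives the cross-conjugated lithium dienolate, which is C-alkylated by the bromoacetate on the face opposite the neighbouring isopropenyl group (enolate alkylation), so the new centre is set trans by the adjacent carvone stereocentre and can still settle to this more stable arrangement.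

Step 2
Reactants: 4 keto ester
Product: 5 methyl 2-[(1R,6S)-3-methyl-6-(prop-1-en-2-yl)-2-(2-tosylhydrazinylidene)cyclohex-3-en-1-yl]acetate (C=N geometry of no consequence)
Conditions: TsNHNH2, AcOH (cat.), MeOH, 50 °C
Reagents that add atoms: p-toluenesulfonyl hydrazide, Cc1ccc(cc1)S(=O)(=O)NN
Why: Acid-catalysed condensation of the enone carbonyl with the sulfonyl hydrazide (hydrazone formation) should proceed without touching the ester, methanol being chosen to exclude ester exchange, and the trans side chain is the thermodynamically preferred epimer.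

Step 3
Reactants: 5 tosylhydrazone
Product: 7 methyl 2-[(1S,6S)-3-methyl-6-(prop-1-en-2-yl)cyclohex-2-en-1-yl]acetate, via allylic diazene 6 (not isolated)
Conditions: catecholborane, CHCl3, 0 °C to rt; NaOAc·3H2O, reflux
Reagents that add atoms: none
Why: Hydride adds to the C=N carbon, acetate-induced loss of sulfinate gives the allylic diazene, and its retro-ene loss of N2 moves the double bond to the former carbonyl carbon (reductive alkene transposition of an enone tosylhydrazone); no stereocentre is created or disturbed.

Step 4
Reactants: 7 methyl ester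
Product: 8 2-[(1S,6S)-3-methyl-6-(prop-1-en-2-yl)cyclohex-2-en-1-yl]acetic acid
Conditions: LiOH, THF/MeOH/H2O, rt; then 1 M HCl to pH 3 at 0 °C
Reagents that add atoms: lithium hydroxide, [Li+].[OH-]
Why: Saponification of an unhindered methyl ester should free the acid under basic conditions that leave both alkenes untouched, and the ring stereocentre β to the carboxyl group cannot epimerise.

Step 5
Reactants: 8 ring-A acetic acid
Product: 9 cis-fused iodolactone, 7-iodo-7-methyl-4-(prop-1-en-2-yl)hexahydro-1-benzofuran-2(3H)-one (lactone oxygen syn to the C3 methylene, iodine anti to that oxygen, isopropenyl trans to the C3 methylene)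
Conditions: I2, KI, NaHCO3, THF/H2O, 0 °C, dark
Reagents that add atoms: iodine, [I][I]
Why: Iodine adds reversibly to both alkenes, but only the iodonium ion of the ring alkene that lies on the face away from the side chain is trapped, the carboxylate attacking the ring methine C2 from its own face while the C–I bond forms on the methyl-bearing C3 in a trans-diaxial opening of the half-chair. The closest known reaction type is the bicarbonate-buffered, kinetically controlled iodolactonisation of cyclohex-2-enylacetic acids to cis-fused iodolactones. The one ring closed is the γ-lactone, formed in the 5-exo mode (C3 stays outside the new ring) and cis-fused because a two-atom tether cannot span trans positions. Both new centres are controlled by the existing centre C1 that carries the tether: oxygen at C2 ends syn to the side chain and iodine at C3 anti to oxygen, the arrangement from which the epoxide on the side-chain face follows. The step needs regioselectivity for C2 over the Markovnikov position C3 and chemoselectivity over the isopropenyl group; attack at C3 would require a bridged δ-lactone from a conformer with both ring substituents axial, and closure on the isopropenyl group would be a slower 6-exo process on the less electron-rich 1,1-disubstituted alkene. Low temperature and the buffered aqueous medium should keep the closure kinetic, so that the tertiary iodide neither ionises nor equilibrates.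

Step 6
Reactants: 9 iodolactone
Product: 11 methyl 2-[(1R,2R,3S,6S)-6-methyl-3-(prop-1-en-2-yl)-7-oxabicyclo[4.1.0]heptan-2-yl]acetate, via iodo alkoxide 10 (not isolated)
Conditions: K2CO3, MeOH, 0 °C to rt
Reagents that add atoms: methanol, CO
Why: Methoxide opens the γ-lactone to the methyl ester, and the freed alkoxide, axial and antiperiplanar to the axial tertiary iodide, closes the epoxide by backside displacement (lactone methanolysis then Williamson-type epoxide closure), so the oxygen stays on the side-chain face at the methine and arrives on the same face at the methyl-bearing carbon with inversion there.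

Step 7
Reactants: 11 epoxy ester
Product: 12 N-methoxy-N-methyl-2-[(1R,2R,3S,6S)-6-methyl-3-(prop-1-en-2-yl)-7-oxabicyclo[4.1.0]heptan-2-yl]acetamide
Conditions: MeNHOMe·HCl, iPrMgCl, THF, −20 °C; aq NH4Cl
Reagents that add atoms: N,O-dimethylhydroxylamine hydrochloride, CNOC.Cl
Why: The chloromagnesium amide made from the hydroxylamine salt and iPrMgCl converts the methyl ester into the N-methoxy-N-methylamide at low temperature (ester aminolysis with a magnesium amide), conditions under which a trisubstituted epoxide should not be opened.

Step 8
Reactants: 13 cyclohexane-1,4-diol (cis/trans mixture, used in excess)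
Product: 14 4-(tert-butyldimethylsilyloxy)cyclohexan-1-ol (cis/trans mixture)
Conditions: TBSCl, imidazole, DMF, 0 °C to rt
Reagents that add atoms: tert-butyldimethylsilyl chloride, CC(C)(C)[Si](C)(C)Cl
Why: Statistical monosilylation of the symmetric diol used in excess (silyl ether formation) should give the mono ether, and both diol isomers are acceptable because neither carbinol carbon is a stereocentre of the target at this stage.

Step 9
Reactants: 14 mono-silyl ether
Product: 15 (4-bromocyclohexyloxy)(tert-butyl)dimethylsilane (cis/trans mixture)
Conditions: CBr4, PPh3, CH2Cl2, 0 °C to rt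
Reagents that add atoms: carbon tetrabromide, BrC(Br)(Br)Br
Why: Appel reaction, in which bromide displaces the oxyphosphonium group with inversion under neutral conditions that the silyl ether tolerates; the configuration of the bromide is irrelevant.

Step 10
Reactants: 12 N-methoxy-N-methylamide; 15 bromide
Product: 17 1-[4-(tert-butyldimethylsilyloxy)cyclohexyl]-2-[(1R,2R,3S,6S)-6-methyl-3-(prop-1-en-2-yl)-7-oxabicyclo[4.1.0]heptan-2-yl]ethan-1-one (ring B cis/trans mixture), via Grignard reagent 16 (not isolated)
Conditions: Mg, THF, 40 °C; then 12, THF, −20 to 0 °C; aq NH4Cl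
Reagents that add atoms: none
Why: Magnesium insertion gives the secondary Grignard reagent, which adds once to the amide because the chelated tetrahedral adduct persists until work-up (Weinreb ketone synthesis); the epoxide should survive an organomagnesium reagent in THF at 0 °C, and the cis/trans mixture in ring B is of no consequence.

Step 11
Reactants: 17 ketone
Product: 18 tert-butyldimethyl[(4-{3-[(1R,2R,3S,6S)-6-methyl-3-(prop-1-en-2-yl)-7-oxabicyclo[4.1.0]heptan-2-yl]prop-1-en-2-yl}cyclohexyl)oxy]silane
Conditions: Ph3PCH3Br, KOtBu, THF, 0 to 50 °C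
Reagents that add atoms: methyltriphenylphosphonium bromide, C[P+](c1ccccc1)(c1ccccc1)c1ccccc1.[Br-]
Why: Wittig methylenation with the non-stabilised ylide should convert the ketone into the 1,1-disubstituted alkene; any epimerisation next to the carbonyl is harmless because that ring-B carbon is not yet a stereocentre of consequence, and the epoxide and silyl ether are inert to the ylide.

Step 12
Reactants: 18 silyl ether
Product: 19 4-{3-[(1R,2R,3S,6S)-6-methyl-3-(prop-1-en-2-yl)-7-oxabicyclo[4.1.0]heptan-2-yl]prop-1-en-2-yl}cyclohexan-1-ol (cis/trans mixture)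
Conditions: TBAF, THF, rt
Reagents that add atoms: none
Why: Fluoride cleaves the silicon–oxygen bond (fluoride desilylation) under conditions that leave the epoxide and both alkenes unchanged.

Step 13
Reactants: 19 alcohol
Product: 20 4-{3-[(1R,2R,3S,6S)-6-methyl-3-(prop-1-en-2-yl)-7-oxabicyclo[4.1.0]heptan-2-yl]prop-1-en-2-yl}cyclohexan-1-one
Conditions: Dess–Martin periodinane, pyridine, CH2Cl2, 0 °C to rt
Reagents that add atoms: none
Why: Dess–Martin oxidation of the secondary alcohol, buffered with pyridine so that the liberated acetic acid does not open the epoxide, merges both alcohol isomers into one ketone.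

Step 14
Reactants: 20 4-substituted cyclohexanone
Product: 22 trimethyl{[(4R)-4-{3-[(1R,2R,3S,6S)-6-methyl-3-(prop-1-en-2-yl)-7-oxabicyclo[4.1.0]heptan-2-yl]prop-1-en-2-yl}cyclohex-1-en-1-yl]oxy}silane, via lithium enolate 21 (not isolated)
Conditions: (S,S)-bis(1-phenylethyl)amine, n-BuLi, THF; TMSCl then 20, −100 to −78 °C; Et3N, aq NaHCO3; filtration through Et3N-deactivated silica
Reagents that add atoms: chlorotrimethylsilane, C[Si](C)(C)Cl
Why: The C2-symmetric lithium amide removes one of the two α-methylene protons faster than the other and the enolate is silylated as it forms (desymmetrising deprotonation with internal silyl quench), which makes ring-B C4 a stereocentre under reagent control, the ring-A centres being too remote to interfere.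

Step 15
Reactants: 22 silyl enol ether
Product: 23 (2S,4R)-2-bromo-4-{3-[(1R,2R,3S,6S)-6-methyl-3-(prop-1-en-2-yl)-7-oxabicyclo[4.1.0]heptan-2-yl]prop-1-en-2-yl}cyclohexan-1-one (bromine axial, trans to the C4 side chain)
Conditions: NBS, THF, −78 °C
Reagents that add atoms: N-bromosuccinimide, O=C1CCC(=O)N1Br
Why: Electrophilic bromination of the silyl enol ether occurs only at the enol carbon and far faster than at the two 1,1-disubstituted alkenes; attack along the axial trajectory should give mainly the axial bromide, and any equatorial epimer formed alongside is the product of step 16 and is carried on.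

Step 16
Reactants: 23 axial bromo ketone
Product: 24 (2R,4R)-2-bromo-4-{3-[(1R,2R,3S,6S)-6-methyl-3-(prop-1-en-2-yl)-7-oxabicyclo[4.1.0]heptan-2-yl]prop-1-en-2-yl}cyclohexan-1-one (bromine equatorial, cis to the C4 side chain)
Conditions: Bu4NBr, MeCN, 25 °C; chromatographic separation, axial epimer resubmitted
Reagents that add atoms: tetrabutylammonium bromide, [Br-].CCCC[N+](CCCC)(CCCC)CCCC
Why: Bromide displaces bromide at the carbonyl-activated carbon with inversion (identity SN2 exchange, the process behind halide-induced epimerisation of α-bromo carbonyl compounds), so the two epimers equilibrate without enolisation, without acid and without touching C4; in a polar aprotic solvent the equatorial bromide should be favoured, and a Lewis-acid-free bromide source spares the epoxide.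

Step 17
Reactants: 24 equatorial bromo ketone
Product: 25 (1S,2R,4R)-2-bromo-1-methyl-4-{3-[(1R,2R,3S,6S)-6-methyl-3-(prop-1-en-2-yl)-7-oxabicyclo[4.1.0]heptan-2-yl]prop-1-en-2-yl}cyclohexan-1-ol (CNP0213097.1)
Conditions: MeMgBr, THF, −78 °C; aq NH4Cl at −78 °C
Reagents that add atoms: methylmagnesium bromide, C[Mg]Br
Why: Grignard 1,2-addition to a 2-halocyclohexanone places the new alkyl group trans to the halogen; with bromine and side chain both equatorial the methyl should enter along the equatorial trajectory, since axial attack would push the forming alkoxide into eclipse with the C–Br bond, which gives axial OH cis to bromine and equatorial methyl, and the cold quench should prevent semipinacol ring contraction of the bromohydrin alkoxide.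

**Compound list**
1 | (S)-(+)-carvone | CC1=CC[C@@H](CC1=O)C(C)=C | starting material
2 | methyl bromoacetate | COC(=O)CBr | starting material
3 | lithium dienolate of carvone (cross-conjugated, enolate double bond toward the former α'-methylene) | CC1=CC[C@@H](C=C1O[Li])C(C)=C | intermediate
4 | methyl 2-[(1R,6S)-3-methyl-2-oxo-6-(prop-1-en-2-yl)cyclohex-3-en-1-yl]acetate | COC(=O)C[C@@H]1[C@@H](C(C)=C)CC=C(C)C1=O | intermediate
5 | tosylhydrazone of 4 | COC(=O)C[C@@H]1[C@@H](C(C)=C)CC=C(C)C1=NNS(=O)(=O)c1ccc(C)cc1 | intermediate
6 | allylic diazene (configuration at the diazene-bearing carbon undefined, lost on N2 extrusion) | COC(=O)C[C@@H]1[C@@H](C(C)=C)CC=C(C)C1N=N | intermediate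
7 | methyl 2-[(1S,6S)-3-methyl-6-(prop-1-en-2-yl)cyclohex-2-en-1-yl]acetate | COC(=O)C[C@@H]1[C@@H](C(C)=C)CCC(C)=C1 | intermediate
8 | 2-[(1S,6S)-3-methyl-6-(prop-1-en-2-yl)cyclohex-2-en-1-yl]acetic acid | OC(=O)C[C@@H]1[C@@H](C(C)=C)CCC(C)=C1 | intermediate
9 | cis-fused iodolactone (tertiary iodide anti to lactone oxygen) | O=C1C[C@@H]2[C@@H](C(C)=C)CC[C@@](C)(I)[C@@H]2O1 | intermediate
10 | potassium alkoxide of the trans-iodohydrin methyl ester | COC(=O)C[C@@H]1[C@@H](C(C)=C)CC[C@@](C)(I)[C@@H]1[O-].[K+] | intermediate
11 | methyl 2-[(1R,2R,3S,6S)-6-methyl-3-(prop-1-en-2-yl)-7-oxabicyclo[4.1.0]heptan-2-yl]acetate | COC(=O)C[C@@H]1[C@@H](C(C)=C)CC[C@]2(C)O[C@H]12 | intermediate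
12 | N-methoxy-N-methylamide of the epoxy acid | CON(C)C(=O)C[C@@H]1[C@@H](C(C)=C)CC[C@]2(C)O[C@H]12 | intermediate
13 | cyclohexane-1,4-diol (cis/trans mixture) | OC1CCC(O)CC1 | starting material
14 | 4-(tert-butyldimethylsilyloxy)cyclohexan-1-ol (cis/trans mixture) | CC(C)(C)[Si](C)(C)OC1CCC(O)CC1 | intermediate
15 | (4-bromocyclohexyloxy)(tert-butyl)dimethylsilane (cis/trans mixture) | CC(C)(C)[Si](C)(C)OC1CCC(Br)CC1 | intermediate
16 | 4-(tert-butyldimethylsilyloxy)cyclohexylmagnesium bromide | CC(C)(C)[Si](C)(C)OC1CCC([Mg]Br)CC1 | intermediate
17 | ketone joining the ring-A CH2 to the 4-silyloxycyclohexyl ring | CC(C)(C)[Si](C)(C)OC1CCC(CC1)C(=O)C[C@@H]1[C@@H](C(C)=C)CC[C@]2(C)O[C@H]12 | intermediate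
18 | methylenated silyl ether | CC(C)(C)[Si](C)(C)OC1CCC(CC1)C(=C)C[C@@H]1[C@@H](C(C)=C)CC[C@]2(C)O[C@H]12 | intermediate
19 | ring-B cyclohexanol (cis/trans mixture) | OC1CCC(CC1)C(=C)C[C@@H]1[C@@H](C(C)=C)CC[C@]2(C)O[C@H]12 | intermediate
20 | ring-B cyclohexanone | O=C1CCC(CC1)C(=C)C[C@@H]1[C@@H](C(C)=C)CC[C@]2(C)O[C@H]12 | intermediate
21 | lithium enolate of 20, (4R) in ring B | C=C(C[C@@H]1[C@@H](C(=C)C)CC[C@]2(C)O[C@H]12)[C@@H]1CCC(O[Li])=CC1 | intermediate
22 | trimethylsilyl enol ether, (4R) in ring B | C=C(C[C@@H]1[C@@H](C(=C)C)CC[C@]2(C)O[C@H]12)[C@@H]1CCC(O[Si](C)(C)C)=CC1 | intermediate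
23 | (2S,4R)-2-bromo ketone (Br axial, trans to side chain) | C=C(C[C@@H]1[C@@H](C(=C)C)CC[C@]2(C)O[C@H]12)[C@@H]1CCC(=O)[C@@H](Br)C1 | intermediate
24 | (2R,4R)-2-bromo ketone (Br equatorial, cis to side chain) | C=C(C[C@@H]1[C@@H](C(=C)C)CC[C@]2(C)O[C@H]12)[C@@H]1CCC(=O)[C@H](Br)C1 | intermediate
25 | (1S,2R,4R)-2-bromo-1-methyl-4-{3-[(1R,2R,3S,6S)-6-methyl-3-(prop-1-en-2-yl)-7-oxabicyclo[4.1.0]heptan-2-yl]prop-1-en-2-yl}cyclohexan-1-ol | C=C(C[C@@H]1[C@@H](C(=C)C)CC[C@]2(C)O[C@H]12)[C@@H]1CC[C@](C)(O)[C@H](Br)C1 | target

**Step count and risks**
Total step count: 17. Longest linear sequence: 15 steps (steps 1–7 and 10–17); the ring-B branch is steps 8–9.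

Steps most likely to fail:

1. Step 5 (key step). The carboxylate may instead capture the iodonium ion of the isopropenyl group in a six-membered closure, close at the methyl-bearing carbon, or the tertiary iodide may ionise. Fallback: a hydroxyl-directed epoxidation replaces the lactone relay. It sets out from ester 7: LiAlH4 in THF at 0 °C should give the homoallylic alcohol F1. VO(acac)2 with tert-butyl hydroperoxide in toluene should deliver oxygen to the nearer, trisubstituted ring alkene from the face of the hydroxyethyl chain and give the syn epoxy alcohol F2. Dess–Martin oxidation with pyridine should give the epoxy aldehyde F3; addition of Grignard reagent 16 at −78 °C the carbinol F4 (mixture at the new carbinol carbon); and a second Dess–Martin oxidation rejoins the route at ketone 17.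

2. Step 16. The equilibrium between axial and equatorial bromide may lie too little on the equatorial side, and elimination to the enone may compete on long exposure to bromide. Fallback: bromide is introduced as a nucleophile with inversion instead of by equilibration. It sets out from silyl enol ether 22: MeLi in THF at 0 °C regenerates lithium enolate 21, and 2-(phenylsulfonyl)-3-phenyloxaziridine at −78 °C should hydroxylate it along the axial trajectory to the trans α-hydroxy ketone F8. Tf2O with 2,6-lutidine at −78 °C should give the α-triflate F9. One equivalent of Bu4NBr at −40 °C should displace the triflate with inversion and return to the route at equatorial bromo ketone 24, with no excess bromide left to re-equilibrate it.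

3. Step 10. Magnesium halide may open or rearrange the epoxide, the hindered secondary Grignard reagent may enolise the amide rather than add, and Grignard formation may be eroded by coupling and elimination. Fallback: ring B is built by cycloaddition instead of being added as a nucleophile. It sets out from amide 12: vinylmagnesium bromide at −78 °C (fast addition of an unhindered reagent) should give the vinyl ketone F5. Thermal Diels–Alder reaction with 2-(tert-butyldimethylsilyloxy)buta-1,3-diene in toluene at 90 °C should give the 1,4-("para") adduct F6 (mixture at the ring-B carbon, which is of no consequence). Wittig methylenation as in step 11 should give F7, and TBAF buffered with acetic acid cleaves the silyl enol ether and comes back to the route at ketone 20, bypassing 13–19.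

Further compounds
F1 | step 5 | 2-[(1S,6S)-3-methyl-6-(prop-1-en-2-yl)cyclohex-2-en-1-yl]ethan-1-ol | OCC[C@@H]1[C@@H](C(C)=C)CCC(C)=C1
F2 | step 5 | 2-[(1R,2R,3S,6S)-6-methyl-3-(prop-1-en-2-yl)-7-oxabicyclo[4.1.0]heptan-2-yl]ethan-1-ol | OCC[C@@H]1[C@@H](C(C)=C)CC[C@]2(C)O[C@H]12
F3 | step 5 | 2-[(1R,2R,3S,6S)-6-methyl-3-(prop-1-en-2-yl)-7-oxabicyclo[4.1.0]heptan-2-yl]acetaldehyde | O=CC[C@@H]1[C@@H](C(C)=C)CC[C@]2(C)O[C@H]12
F4 | step 5 | 1-[4-(tert-butyldimethylsilyloxy)cyclohexyl]-2-[(1R,2R,3S,6S)-6-methyl-3-(prop-1-en-2-yl)-7-oxabicyclo[4.1.0]heptan-2-yl]ethan-1-ol (mixture at the carbinol carbon) | CC(C)(C)[Si](C)(C)OC1CCC(CC1)C(O)C[C@@H]1[C@@H](C(C)=C)CC[C@]2(C)O[C@H]12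
F5 | step 10 | 1-[(1R,2R,3S,6S)-6-methyl-3-(prop-1-en-2-yl)-7-oxabicyclo[4.1.0]heptan-2-yl]but-3-en-2-one | C=CC(=O)C[C@@H]1[C@@H](C(C)=C)CC[C@]2(C)O[C@H]12
F6 | step 10 | 1-[4-(tert-butyldimethylsilyloxy)cyclohex-3-en-1-yl]-2-[(1R,2R,3S,6S)-6-methyl-3-(prop-1-en-2-yl)-7-oxabicyclo[4.1.0]heptan-2-yl]ethan-1-one (mixture at the ring-B carbon) | CC(C)(C)[Si](C)(C)OC1=CCC(CC1)C(=O)C[C@@H]1[C@@H](C(C)=C)CC[C@]2(C)O[C@H]12
F7 | step 10 | tert-butyldimethylsilyl enol ether of ketone 20 (mixture at the ring-B carbon) | CC(C)(C)[Si](C)(C)OC1=CCC(CC1)C(=C)C[C@@H]1[C@@H](C(C)=C)CC[C@]2(C)O[C@H]12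
F8 | step 16 | (2S,4R)-2-hydroxy-4-{3-[(1R,2R,3S,6S)-6-methyl-3-(prop-1-en-2-yl)-7-oxabicyclo[4.1.0]heptan-2-yl]prop-1-en-2-yl}cyclohexan-1-one (OH axial, trans to side chain) | C=C(C[C@@H]1[C@@H](C(=C)C)CC[C@]2(C)O[C@H]12)[C@@H]1CCC(=O)[C@@H](O)C1
F9 | step 16 | trifluoromethanesulfonate of F8 | C=C(C[C@@H]1[C@@H](C(=C)C)CC[C@]2(C)O[C@H]12)[C@@H]1CCC(=O)[C@@H](OS(=O)(=O)C(F)(F)F)C1
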